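## Retrosynthetic overview

- The target is reached from a C4 formyl ester by four closing operations: aldehyde to methyl via the tosylhydrazone, ester demethylation, desilylation and O-propanoylation at C15.
- The formyl ester comes from a [3,3] ring contraction of a dihydropyran. The feature used is ring A (C1, C2, C3, C4, C5, C10): its alkene sits at C1=C10, allylic to C5, and C4 carries two one-carbon groups (C19 and C18). The C4–C5 bond is therefore the retron of a Claisen shift of an enol ether linked through O to C1, with C19 as the enol ether carbon.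
- The dihydropyran comes from alkoxy exchange within a hydroxy β-methoxyacrylate, made by reagent-controlled reduction of an enone, itself from Nozaki–Hiyama–Kishi union (C10–C1 bond) of a ring B alkenyl triflate with a C1–C4/C18/C19 aldehyde.
- The ring B triflate comes from 2-methylcyclohexenone: asymmetric conjugate methylation (C8), Mukaiyama–Michael addition to butenone (C9), olefination (C13=C14). The aldehyde comes from methyl 5,5-dimethoxypentanoate by formylation and O-methylation.
- Ring order: ring B is carried from the cyclohexenone, the dihydropyran is closed in step 12, and ring A is closed last, in step 13, at the expense of the dihydropyran.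

Key step: step 13

Remarks on the chemistry:
- Halimane numbering (C1–C20) is used for all intermediates.
- The silyl ether is tert-butyldiphenylsilyl, chosen for tolerance of the mildly acidic step 12.
- The C19 aldehyde is taken to methyl through its tosylhydrazone. Free hydrazine with hot hydroxide would be expected to close a pyrazolone onto the geminal ester or to deformylate the non-enolisable formyl ester.
- In step 1 the ligand antipode is the one that gives the 3R enolate.
- Methyl 5,5-dimethoxypentanoate is taken as a purchasable starting material.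

## Route

Step 1
Reactants: 1 2-methylcyclohex-2-en-1-one
Product: 3 (R)-[(2,3-dimethylcyclohex-1-en-1-yl)oxy]trimethylsilane, via dimethylaluminium enolate 2 (not isolated)
Conditions: Me3Al, copper thiophene-2-carboxylate Cu(O2C-C4H3S) (monovalent copper, 2 mol %), chiral binaphthol phosphoramidite ligand (4 mol %), Et2O, −30 °C; then TMSOTf, THF, −30 → 0 °C
Reagents that add atoms: trimethylaluminium C[Al](C)C; trimethylsilyl trifluoromethanesulfonate C[Si](C)(C)OS(=O)(=O)C(F)(F)F
Why: Copper-catalysed asymmetric conjugate addition of methyl to the α-substituted enone should set C8 (the 3R centre) under ligand control, and O-silylation of the regiodefined aluminium enolate stores the tetrasubstituted enolate needed for the quaternary centre.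

Step 2
Reactants: 3 (R)-[(2,3-dimethylcyclohex-1-en-1-yl)oxy]trimethylsilane; 4 but-3-en-2-one
Product: 5 (2S,3R)-2,3-dimethyl-2-(3-oxobutyl)cyclohexan-1-one (methyl groups cis)
Conditions: BF3·OEt2, i-PrOH, CH2Cl2, −78 °C
Reagents that add atoms: none
Why: Mukaiyama–Michael addition in which the activated enone should approach the silyl enol ether anti to the C3 methyl (held pseudoaxial by A(1,2) strain), so that the oxobutyl chain enters trans to it and the quaternary C9 forms with the two methyl groups cis; the acidic medium avoids aldol closure of the 1,5-diketone.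

Step 3
Reactants: 5 (2S,3R)-2,3-dimethyl-2-(3-oxobutyl)cyclohexan-1-one; 6 triethyl phosphonoacetate
Product: 7 ethyl (E)-5-[(1S,2R)-1,2-dimethyl-6-oxocyclohexyl]-3-methylpent-2-enoate
Conditions: NaH, THF, 0 → 50 °C; E isomer separated by chromatography
Reagents that add atoms: none
Why: Horner–Wadsworth–Emmons olefination is expected only at the unhindered methyl ketone, the ring ketone being shielded by the adjacent quaternary carbon, and should favour the E enoate, the minor Z isomer being removed by chromatography.

Step 4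
Reactants: 7 ethyl (E)-5-[(1S,2R)-1,2-dimethyl-6-oxocyclohexyl]-3-methylpent-2-enoate
Product: 9 ethyl (E)-5-[(1S,6R)-1,6-dimethyl-2-(trifluoromethanesulfonyloxy)cyclohex-2-en-1-yl]-3-methylpent-2-enoate, via potassium enolate 8 (not isolated)
Conditions: KN(SiMe3)2, THF, −78 °C; then PhNTf2, −78 → 0 °C
Reagents that add atoms: N-phenylbis(trifluoromethanesulfonimide) O=S(=O)(N(c1ccccc1)S(=O)(=O)C(F)(F)F)C(F)(F)F
Why: Kinetic deprotonation at the only enolisable ring position (the other α-carbon is quaternary) should be much faster than γ-deprotonation of the β,β-disubstituted enoate, and O-sulfonylation of the enolate fixes the alkene at C10=C5 as the enol triflate.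

Step 5
Reactants: 9 ethyl (E)-5-[(1S,6R)-1,6-dimethyl-2-(trifluoromethanesulfonyloxy)cyclohex-2-en-1-yl]-3-methylpent-2-enoate
Product: 10 (5R,6S)-6-[(E)-5-hydroxy-3-methylpent-3-en-1-yl]-5,6-dimethylcyclohex-1-en-1-yl trifluoromethanesulfonate
Conditions: i-Bu2AlH, CH2Cl2, −78 °C; aqueous potassium sodium tartrate (KNaC4H4O6) work-up
Reagents that add atoms: none
Why: 1,2-Reduction of the enoate by the aluminium hydride at low temperature gives the E allylic alcohol, alkenyl triflates being inert to the reagent at −78 °C.

Step 6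
Reactants: 10 (5R,6S)-6-[(E)-5-hydroxy-3-methylpent-3-en-1-yl]-5,6-dimethylcyclohex-1-en-1-yl trifluoromethanesulfonate
Product: 11 (5R,6S)-6-{(E)-5-[(tert-butyldiphenylsilyl)oxy]-3-methylpent-3-en-1-yl}-5,6-dimethylcyclohex-1-en-1-yl trifluoromethanesulfonate
Conditions: TBDPSCl, imidazole, CH2Cl2, 0 °C → rt
Reagents that add atoms: tert-butyl(chloro)diphenylsilane CC(C)(C)[Si](Cl)(c1ccccc1)c1ccccc1
Why: Standard silylation of the primary alcohol with a silyl group that should survive the mild acid of step 12, the heat of step 13 and the thiolate of step 16.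

Step 7
Reactants: 12 methyl 5,5-dimethoxypentanoate
Product: 14 methyl (E)-5,5-dimethoxy-2-(methoxymethylidene)pentanoate, via sodium formyl ester enolate 13 (not isolated)
Conditions: NaH, HCO2Me, cat. MeOH, THF, 0 °C → rt; then DMF, Me2SO4, 0 °C → rt
Reagents that add atoms: methyl formate COC=O; dimethyl sulfate COS(=O)(=O)OC
Why: Crossed Claisen condensation with the non-enolisable formate gives the stabilised formyl ester enolate, whose O-methylation by the hard electrophile in a dipolar solvent should give the β-methoxyacrylate (mainly E; the geometry is of no consequence later).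

Step 8
Reactants: 14 methyl (E)-5,5-dimethoxy-2-(methoxymethylidene)pentanoate
Product: 15 methyl (E)-2-(methoxymethylidene)-5-oxopentanoate
Conditions: AcOH/THF/H2O, rt
Reagents that add atoms: water O
Why: Selective acid hydrolysis of the dimethyl acetal, the push–pull β-methoxyacrylate being much less prone to hydrolysis under these mild conditions.

Step 9
Reactants: 11 (5R,6S)-6-{(E)-5-[(tert-butyldiphenylsilyl)oxy]-3-methylpent-3-en-1-yl}-5,6-dimethylcyclohex-1-en-1-yl trifluoromethanesulfonate; 15 methyl (E)-2-(methoxymethylidene)-5-oxopentanoate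
Product: 17 methyl (E)-5-[(5R,6S)-6-{(E)-5-[(tert-butyldiphenylsilyl)oxy]-3-methylpent-3-en-1-yl}-5,6-dimethylcyclohex-1-en-1-yl]-5-hydroxy-2-(methoxymethylidene)pentanoate (both C5 epimers; C5 of the pentanoate is C1 of the halimane), via alkenylchromium dichloride 16 (not isolated)
Conditions: CrCl2, NiCl2 (2 mol %), DMF, rt
Reagents that add atoms: none
Why: Nozaki–Hiyama–Kishi coupling, in which nickel-catalysed formation of the alkenylchromium species from the hindered triflate and its chemoselective addition to the aldehyde tolerate the silyl ether and the acrylate ester; the C1 carbinol forms as an epimer mixture that is erased in step 10.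

Step 10
Reactants: 17 the C1 carbinol mixture
Product: 18 methyl (E)-5-[(5R,6S)-6-{(E)-5-[(tert-butyldiphenylsilyl)oxy]-3-methylpent-3-en-1-yl}-5,6-dimethylcyclohex-1-en-1-yl]-2-(methoxymethylidene)-5-oxopentanoate
Conditions: Dess–Martin periodinane, NaHCO3, CH2Cl2, 0 °C → rt
Reagents that add atoms: none
Why: Buffered Dess–Martin oxidation of the secondary allylic alcohol converges both epimers to the enone without touching the enol ether or the silyl ether.

Step 11
Reactants: 18 the C1 enone
Product: 19 methyl (2E,5S)-5-[(5R,6S)-6-{(E)-5-[(tert-butyldiphenylsilyl)oxy]-3-methylpent-3-en-1-yl}-5,6-dimethylcyclohex-1-en-1-yl]-5-hydroxy-2-(methoxymethylidene)pentanoate (1S in halimane numbering)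
Conditions: (R)-2-methyl-CBS-oxazaborolidine (20 mol %), catecholborane, toluene, −78 °C
Reagents that add atoms: none
Why: Corey–Bakshi–Shibata reduction, in which the (R)-oxazaborolidine should treat the α-branched cyclohexenyl group as the large substituent and deliver hydride to give the S carbinol at C1 under reagent control; catecholborane does not hydroborate the alkenes at this temperature.

Step 12
Reactants: 19 the (1S) hydroxy β-methoxyacrylate
Product: 20 methyl (2S)-2-[(5R,6S)-6-{(E)-5-[(tert-butyldiphenylsilyl)oxy]-3-methylpent-3-en-1-yl}-5,6-dimethylcyclohex-1-en-1-yl]-3,4-dihydro-2H-pyran-5-carboxylate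
Conditions: PPTS (10 mol %), toluene, 80 °C, MeOH removed over 5 Å molecular sieves
Reagents that add atoms: none
Why: Acid-catalysed alkoxy exchange at the β-carbon of the β-methoxyacrylate (addition of the C1 hydroxyl to the C-protonated oxocarbenium ion, then loss of methanol) closes the six-membered vinylogous carbonate; the C1–O bond is not broken, so C1 stays S, and the deactivated acrylate ester should not lactonise.

Step 13
Reactants: 20 the C1-linked dihydropyran
Product: 21 methyl (4S,5S,8R,9S)-15-[(tert-butyldiphenylsilyl)oxy]-19-oxohalima-1(10),13E-dien-18-oate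
Conditions: toluene (0.01 M, degassed), 2,6-di-tert-butyl-4-methylpyridine (0.2 equiv), base-washed sealed tube, about 190 °C
Reagents that add atoms: none
Why: A concerted [3,3] sigmatropic (Claisen) shift through C4=C19–O–C1–C10=C5 joins C4 to C5 as C1–O breaks, moves the alkene to C1=C10 and releases C19 as the aldehyde. The closest known reaction type is the thermal ring contraction of 2-alkenyl-3,4-dihydro-2H-pyrans to cyclohexenecarbaldehydes, here helped by the ester on the enol ether carbon as in the rearrangement of allyl β-alkoxyacrylates to α-formyl esters. Ring A (C1, C2, C3, C4, C5, C10) closes as a six-membered carbocycle by pericyclic C4–C5 bond formation across the existing C1–C2–C3–C4 tether, which permits only a boat-like transition state with C1 and C4 as bridgeheads of a bicyclo[2.2.2]-like array. C5 is controlled by C1: A(1,2) strain with the quaternary C9 keeps H1 pointing to C9 and C2 syn to C5, so in the 1S isomer the C1–O bond lies on the ring B face that carries the C9 methyl and the suprafacial shift delivers C4 to that same face. C4 is controlled by the boat, which places the ring enol ether carbon C19 cis to C6 and the exocyclic ester C18 cis to H5. The step needs the concerted path to outrun retro-hetero-Diels–Alder fragmentation and acid-promoted ionisation of the allylic C1–O bond, which would lose the C1-to-C5 transfer; the acceptor-lowered barrier, high dilution, base-washed glass and the hindered pyridine serve this.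

Step 14
Reactants: 21 the C19 aldehyde
Product: 22 methyl (4S,5S,8R,9S)-15-[(tert-butyldiphenylsilyl)oxy]-19-[(E)-2-(4-methylbenzenesulfonyl)hydrazinylidene]halima-1(10),13E-dien-18-oate
Conditions: TsNHNH2, EtOH, 50 °C
Reagents that add atoms: 4-methylbenzenesulfonohydrazide Cc1ccc(cc1)S(=O)(=O)NN
Why: Condensation of the neopentyl aldehyde with tosylhydrazide, whose sulfonylated nitrogen is too weak a nucleophile to close a pyrazolone onto the neighbouring hindered ester.

Step 15
Reactants: 22 the C19 tosylhydrazone
Product: 24 methyl (4S,5S,8R,9S)-15-[(tert-butyldiphenylsilyl)oxy]halima-1(10),13E-dien-18-oate, via N-boryl tosylhydrazine 23 (not isolated)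
Conditions: catecholborane, CHCl3, 0 °C → rt; then NaOAc·3H2O, reflux
Reagents that add atoms: none
Why: Kabalka variant of the Caglioti reduction (hydroboration of C=N, then acetate-induced loss of sulfinate and of N2 from the alkyldiazene) should turn CH=N into the C19 methyl under non-basic conditions that spare the ester and the non-conjugated alkenes and leave C4 untouched.

Step 16
Reactants: 24 the C18 methyl ester
Product: 25 (4S,5S,8R,9S)-15-[(tert-butyldiphenylsilyl)oxy]halima-1(10),13E-dien-18-oic acid
Conditions: LiSPr, HMPA, rt; then dilute HCl to pH 3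
Reagents that add atoms: none
Why: SN2 demethylation by thiolate at the methyl carbon avoids attack at the shielded carbonyl of the tertiary ester, as is usual for C4 esters of diterpenoid acids.

Step 17
Reactants: 25 the silyl ether acid
Product: 26 (4S,5S,8R,9S)-15-hydroxyhalima-1(10),13E-dien-18-oic acid
Conditions: Bu4NF, THF, rt; aqueous NH4Cl work-up
Reagents that add atoms: none
Why: Fluoride-induced cleavage of the silyl ether frees the primary allylic alcohol.

Step 18
Reactants: 26 the hydroxy acid
Product: 27 (4S,5S,8R,9S)-15-(propanoyloxy)halima-1(10),13E-dien-18-oic acid (CNP0223570.1)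
Conditions: (EtCO)2O, pyridine, DMAP (5 mol %), CH2Cl2, 0 °C; then aqueous NaHCO3/THF, rt; acidify to pH 3–4
Reagents that add atoms: propanoic anhydride CCC(=O)OC(=O)CC
Why: DMAP-catalysed acylation takes the unhindered primary allylic alcohol, and any mixed anhydride at the hindered C18 acid should be hydrolysed at its propanoyl carbonyl during the bicarbonate stir.

## Compound list

1 | 2-methylcyclohex-2-en-1-one | CC1=CCCCC1=O | starting material
2 | dimethylaluminium (R)-2,3-dimethylcyclohex-1-en-1-olate | C[C@@H]1CCCC(O[Al](C)C)=C1C | intermediate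
3 | (R)-[(2,3-dimethylcyclohex-1-en-1-yl)oxy]trimethylsilane | C[C@@H]1CCCC(O[Si](C)(C)C)=C1C | intermediate
4 | but-3-en-2-one | CC(=O)C=C | starting material
5 | (2S,3R)-2,3-dimethyl-2-(3-oxobutyl)cyclohexan-1-one | CC(=O)CC[C@]1(C)C(=O)CCC[C@H]1C | intermediate
6 | triethyl phosphonoacetate | CCOC(=O)CP(=O)(OCC)OCC | starting material
7 | ethyl (E)-5-[(1S,2R)-1,2-dimethyl-6-oxocyclohexyl]-3-methylpent-2-enoate | CCOC(=O)/C=C(\C)CC[C@]1(C)C(=O)CCC[C@H]1C | intermediate
8 | potassium enolate of 7 (C10–O, C10=C5) | CCOC(=O)/C=C(\C)CC[C@]1(C)C([O-])=CCC[C@H]1C.[K+] | intermediate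
9 | ethyl (E)-5-[(1S,6R)-1,6-dimethyl-2-(trifluoromethanesulfonyloxy)cyclohex-2-en-1-yl]-3-methylpent-2-enoate | CCOC(=O)/C=C(\C)CC[C@]1(C)C(OS(=O)(=O)C(F)(F)F)=CCC[C@H]1C | intermediate
10 | (5R,6S)-6-[(E)-5-hydroxy-3-methylpent-3-en-1-yl]-5,6-dimethylcyclohex-1-en-1-yl trifluoromethanesulfonate | OC/C=C(\C)CC[C@]1(C)C(OS(=O)(=O)C(F)(F)F)=CCC[C@H]1C | intermediate
11 | (5R,6S)-6-{(E)-5-[(tert-butyldiphenylsilyl)oxy]-3-methylpent-3-en-1-yl}-5,6-dimethylcyclohex-1-en-1-yl trifluoromethanesulfonate | CC(C)(C)[Si](c1ccccc1)(c1ccccc1)OC/C=C(\C)CC[C@]1(C)C(OS(=O)(=O)C(F)(F)F)=CCC[C@H]1C | intermediate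
12 | methyl 5,5-dimethoxypentanoate | COC(=O)CCCC(OC)OC | starting material
13 | sodium enolate of methyl 2-formyl-5,5-dimethoxypentanoate | [Na+].[O-]C=C(CCC(OC)OC)C(=O)OC | intermediate
14 | methyl (E)-5,5-dimethoxy-2-(methoxymethylidene)pentanoate | CO/C=C(\CCC(OC)OC)C(=O)OC | intermediate
15 | methyl (E)-2-(methoxymethylidene)-5-oxopentanoate | CO/C=C(\CCC=O)C(=O)OC | intermediate
16 | alkenylchromium dichloride from 11 (Cr on C10) | CC(C)(C)[Si](c1ccccc1)(c1ccccc1)OC/C=C(\C)CC[C@]1(C)C([Cr](Cl)Cl)=CCC[C@H]1C | intermediate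
17 | methyl (E)-5-[(5R,6S)-6-{(E)-5-[(tert-butyldiphenylsilyl)oxy]-3-methylpent-3-en-1-yl}-5,6-dimethylcyclohex-1-en-1-yl]-5-hydroxy-2-(methoxymethylidene)pentanoate, both carbinol epimers | CC(C)(C)[Si](c1ccccc1)(c1ccccc1)OC/C=C(\C)CC[C@]1(C)C(C(O)CC/C(=C\OC)C(=O)OC)=CCC[C@H]1C | intermediate
18 | methyl (E)-5-[(5R,6S)-6-{(E)-5-[(tert-butyldiphenylsilyl)oxy]-3-methylpent-3-en-1-yl}-5,6-dimethylcyclohex-1-en-1-yl]-2-(methoxymethylidene)-5-oxopentanoate | CC(C)(C)[Si](c1ccccc1)(c1ccccc1)OC/C=C(\C)CC[C@]1(C)C(C(=O)CC/C(=C\OC)C(=O)OC)=CCC[C@H]1C | intermediate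
19 | methyl (2E,5S)-5-[(5R,6S)-6-{(E)-5-[(tert-butyldiphenylsilyl)oxy]-3-methylpent-3-en-1-yl}-5,6-dimethylcyclohex-1-en-1-yl]-5-hydroxy-2-(methoxymethylidene)pentanoate | CC(C)(C)[Si](c1ccccc1)(c1ccccc1)OC/C=C(\C)CC[C@]1(C)C([C@@H](O)CC/C(=C\OC)C(=O)OC)=CCC[C@H]1C | intermediate
20 | methyl (2S)-2-[(5R,6S)-6-{(E)-5-[(tert-butyldiphenylsilyl)oxy]-3-methylpent-3-en-1-yl}-5,6-dimethylcyclohex-1-en-1-yl]-3,4-dihydro-2H-pyran-5-carboxylate | CC(C)(C)[Si](c1ccccc1)(c1ccccc1)OC/C=C(\C)CC[C@]1(C)C([C@@H]2CCC(C(=O)OC)=CO2)=CCC[C@H]1C | intermediate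
21 | methyl (4S,5S,8R,9S)-15-[(tert-butyldiphenylsilyl)oxy]-19-oxohalima-1(10),13E-dien-18-oate | CC(C)(C)[Si](c1ccccc1)(c1ccccc1)OC/C=C(\C)CC[C@]1(C)C2=CCC[C@](C=O)(C(=O)OC)[C@H]2CC[C@H]1C | intermediate
22 | C19 (E)-tosylhydrazone of 21 | CC(C)(C)[Si](c1ccccc1)(c1ccccc1)OC/C=C(\C)CC[C@]1(C)C2=CCC[C@](/C=N/NS(=O)(=O)c3ccc(C)cc3)(C(=O)OC)[C@H]2CC[C@H]1C | intermediate
23 | N-(1,3,2-benzodioxaborol-2-yl)-N'-tosylhydrazine at C19 | CC(C)(C)[Si](c1ccccc1)(c1ccccc1)OC/C=C(\C)CC[C@]1(C)C2=CCC[C@](CN(B3Oc4ccccc4O3)NS(=O)(=O)c3ccc(C)cc3)(C(=O)OC)[C@H]2CC[C@H]1C | intermediate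
24 | methyl (4S,5S,8R,9S)-15-[(tert-butyldiphenylsilyl)oxy]halima-1(10),13E-dien-18-oate | CC(C)(C)[Si](c1ccccc1)(c1ccccc1)OC/C=C(\C)CC[C@]1(C)C2=CCC[C@](C)(C(=O)OC)[C@H]2CC[C@H]1C | intermediate
25 | (4S,5S,8R,9S)-15-[(tert-butyldiphenylsilyl)oxy]halima-1(10),13E-dien-18-oic acid | CC(C)(C)[Si](c1ccccc1)(c1ccccc1)OC/C=C(\C)CC[C@]1(C)C2=CCC[C@](C)(C(=O)O)[C@H]2CC[C@H]1C | intermediate
26 | (4S,5S,8R,9S)-15-hydroxyhalima-1(10),13E-dien-18-oic acid | OC/C=C(\C)CC[C@]1(C)C2=CCC[C@](C)(C(=O)O)[C@H]2CC[C@H]1C | intermediate
27 | (4S,5S,8R,9S)-15-(propanoyloxy)halima-1(10),13E-dien-18-oic acid (CNP0223570.1) | CCC(=O)OC/C=C(\C)CC[C@]1(C)C2=CCC[C@](C)(C(=O)O)[C@H]2CC[C@H]1C | target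

## Step count and risks

Total step count: 18. Longest linear sequence: 16 steps (steps 1–6, then 9–18); steps 7–8 make the aldehyde partner 15.

Steps most likely to fail:

1. Step 13. The dihydropyran may fragment by retro-hetero-Diels–Alder reaction and recombine, or the allylic C1–O bond may ionise on traces of acid. Either process would lose the transfer of configuration from C1 to C5; slow rearrangement with thermal decomposition is the other failure mode. Fallback: from 11, Stille coupling with tributyl(vinyl)stannane (Pd(PPh3)4, LiCl, THF, reflux) would give the 1-vinylcyclohexene diene F1. A thermal Diels–Alder reaction of F1 with methyl methacrylate (toluene, sealed tube, 140–160 °C) would form ring A with C19 already a methyl group, so it returns to the route at 24 and bypasses steps 9–15. In this variant the C5 face and the exo placement of the ester rest only on the ring B substituents and on the usual exo preference of methacrylates, so regio- and stereoisomers would have to be separated.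

2. Step 2. Formation of the quaternary C9 may be slow against oligomerisation of the enone, or the facial selectivity anti to the C3 methyl may be poor. Fallback: from 3, MeLi (THF, 0 °C) would regenerate the lithium enolate F2. Its conjugate addition to 3-(trimethylsilyl)but-3-en-2-one at −78 °C (Stork–Ganem variant) would give the α-silyl diketone F3. Mild protodesilylation (KF, MeOH, 0 °C, kept short to avoid aldol closure) returns to 5.

3. Step 15. Hydride transfer to the hindered neopentyl hydrazone may stall, or the hydrazine nitrogen may cyclise onto the neighbouring ester before diazene formation. Fallback: from 21, NaBH4 (MeOH, 0 °C) would reduce only the aldehyde to the neopentyl alcohol F4. Phenyl chlorothionoformate with pyridine and DMAP (CH2Cl2) would give the O-phenyl thionocarbonate F5, avoiding a strong base that could trigger retro-aldol loss of formaldehyde. Barton–McCombie deoxygenation (Bu3SnH, AIBN, xylene, 130 °C) returns to 24.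

Further compounds
F1 | step 13 | tert-butyl{[(E)-5-[(1S,6R)-2-ethenyl-1,6-dimethylcyclohex-2-en-1-yl]-3-methylpent-2-en-1-yl]oxy}diphenylsilane | CC(C)(C)[Si](c1ccccc1)(c1ccccc1)OC/C=C(\C)CC[C@]1(C)C(C=C)=CCC[C@H]1C
F2 | step 2 | lithium (R)-2,3-dimethylcyclohex-1-en-1-olate | C[C@@H]1CCCC([O-])=C1C.[Li+]
F3 | step 2 | (2S,3R)-2,3-dimethyl-2-[3-oxo-2-(trimethylsilyl)butyl]cyclohexan-1-one (mixture at the silyl-bearing carbon) | CC(=O)C([Si](C)(C)C)C[C@]1(C)C(=O)CCC[C@H]1C
F4 | step 15 | methyl (4S,5S,8R,9S)-15-[(tert-butyldiphenylsilyl)oxy]-19-hydroxyhalima-1(10),13E-dien-18-oate | CC(C)(C)[Si](c1ccccc1)(c1ccccc1)OC/C=C(\C)CC[C@]1(C)C2=CCC[C@](CO)(C(=O)OC)[C@H]2CC[C@H]1C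
F5 | step 15 | methyl (4S,5S,8R,9S)-15-[(tert-butyldiphenylsilyl)oxy]-19-[(phenoxycarbonothioyl)oxy]halima-1(10),13E-dien-18-oate | CC(C)(C)[Si](c1ccccc1)(c1ccccc1)OC/C=C(\C)CC[C@]1(C)C2=CCC[C@](COC(=S)Oc3ccccc3)(C(=O)OC)[C@H]2CC[C@H]1C
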